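The target is cut at C9–C10 of its tetrahydrofuran (ring atoms O, C7, C8, C9, C10). Numbered from the lactone carbonyl C1 to the methyl C12, the C4–C8 chain with oxygens on C5, C6 and C7 is D-arabinose read from C5 to C1, so three stereocentres are bought. The C7 oxygen, which ends up as the ring oxygen, tethers an electron-poor vinyl sulfone; a C9 radical then closes the ring 5-exo onto the oxygen-bearing carbon C10, forming C9–C10 and setting C10 cis to C7 in one operation. The precursor is a C9 iodide whose C7 oxygen carries an (E)-2-tosylvinyl group, with C5/C6 as an acetonide and C4–O silylated.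

Key step: step 7

Remark: target atom numbers (C1 lactone carbonyl to C12 methyl) are used for all intermediates; lactol 2 is carried as its anomeric mixture, which converges in step 2.

Step 1
Reactants: 1 D-arabinose
Product: 2 3,4-O-isopropylidene-D-arabinopyranose
Conditions: 2,2-dimethoxypropane, TsOH·H2O (cat.), DMF, rt; Et3N quench
Reagents that add atoms: 2,2-dimethoxypropane, COC(C)(C)OC
Why: Kinetic acid-catalysed acetalisation engages the cis-3,4-diol of the pyranose as a five-membered isopropylidene acetal, leaving O1 and O2 free and touching no stereocentre.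

Step 2
Reactants: 2 3,4-O-isopropylidene-D-arabinopyranose; 3 methyltriphenylphosphonium bromide
Product: 4 alkene diol (1,2-dideoxy-4,5-O-isopropylidene-D-arabino-hex-1-enitol; C8=C9 alkene, free C7-OH and C4-OH)
Conditions: KOt-Bu, THF, 0 °C to 50 °C (excess ylide)
Reagents that add atoms: none
Why: Wittig methylenation of the open-chain aldehyde tautomer of the lactol gives the terminal alkene and frees the C4 hydroxyl, while the adjacent alkoxide formed under the basic conditions guards C7 against enolisation.

Step 3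
Reactants: 4 alkene diol
Product: 5 C4 O-TBDPS ether of 4
Conditions: TBDPSCl, imidazole, CH2Cl2, 0 °C
Reagents that add atoms: tert-butyl(chloro)diphenylsilane, CC(C)(C)[Si](Cl)(c1ccccc1)c1ccccc1
Why: Silyl ether formation with the bulky chlorosilane discriminates the primary hydroxyl from the secondary allylic one.

Step 4
Reactants: 5 C4 O-TBDPS ether
Product: 7 C7,C9-diol (2-deoxy-4,5-O-isopropylidene-6-O-TBDPS-D-arabino-hexitol), via C9 alkylborane 6 (not isolated)
Conditions: 9-BBN (2.5 equiv), THF, 0 °C to rt; then NaOH, H2O2, 0 °C to rt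
Reagents that add atoms: hydrogen peroxide, OO
Why: Anti-Markovnikov hydroboration of the monosubstituted alkene with the bulky dialkylborane places boron on terminal C9, and alkaline peroxide oxidation turns the C–B bond into the primary alcohol without creating a stereocentre.

Step 5
Reactants: 7 C7,C9-diol
Product: 8 C9 iodo alcohol (free C7-OH)
Conditions: I2, PPh3, imidazole, CH2Cl2, 0 °C, dark
Reagents that add atoms: iodine, II
Why: Appel-type iodination converts the unhindered primary hydroxyl into the iodide much faster than the flanked secondary C7 hydroxyl.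

Step 6
Reactants: 8 C9 iodo alcohol; 9 ethynyl p-tolyl sulfone
Product: 10 radical precursor (O7 (E)-2-(p-tolylsulfonyl)vinyl ether of 8)
Conditions: N-methylmorpholine (0.2 equiv), CH2Cl2, rt
Reagents that add atoms: none
Why: Amine-catalysed oxa-Michael addition of the C7 hydroxyl to the ethynyl sulfone gives the (E)-β-alkoxyvinyl sulfone under conditions too mild to disturb the primary iodide.

Step 7
Reactants: 10 radical precursor
Product: 11 cis-THF sulfone (2,5-cis oxolane; CH2SO2Tol on C10; acetonide side chain on C7)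
Conditions: Bu3SnH (1.3 equiv, syringe pump), AIBN (0.1 equiv), benzene, 80 °C, 0.01 M
Reagents that add atoms: none
Why: Bu3Sn• abstracts iodine from C9 and the nucleophilic primary radical adds in a polarity-matched fashion to C10, the oxygen-bearing β-carbon of the vinylogous sulfonate, after which the sulfonyl-stabilised C11 radical takes hydrogen from Bu3SnH and carries the chain. The closest known reaction type is the tin hydride mediated cyclisation of β-alkoxyacrylates and β-alkoxyvinyl sulfones to cis-2,5-disubstituted oxolanes. The one ring formed, the THF (O, C7, C8, C9, C10), is closed by 5-exo-trig C9–C10 bond formation. The new stereocentre C10 is controlled by C7: in the chair-like transition state the dioxolanyl group on C7 lies pseudo-equatorial and the s-trans vinyl ether presents the face that leads to the 2,5-cis ring. The step needs cyclisation to outrun direct reduction of the C9 radical and needs cis over trans closure; the first is secured by the electron-poor acceptor held through the C7 oxygen and by slow stannane addition at high dilution, the second by the C7 stereocentre inherited from arabinose.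

Step 8
Reactants: 11 cis-THF sulfone
Product: 14 cis-THF C11 aldehyde, via lithiated sulfone 12 (not isolated), via silyloxy sulfone 13 (not isolated)
Conditions: n-BuLi (1.05 equiv), THF, −78 °C, 10 min; then Me3SiOOSiMe3, −78 to −30 °C; pH 7 buffer; used crude
Reagents that add atoms: bis(trimethylsilyl) peroxide, C[Si](C)(C)OO[Si](C)(C)C
Why: Oxidative desulfonylation of an α-sulfonyl carbanion, in which oxygen transfer from the silyl peroxide gives an α-silyloxy sulfone that expels p-toluenesulfinate to unveil the aldehyde, is run cold and briefly so that the ring oxygen is not eliminated and C10 is not epimerised.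

Step 9
Reactants: 14 cis-THF C11 aldehyde
Product: 15 (11S) secondary alcohol
Conditions: MeMgBr (3 equiv), MgBr2·OEt2 (2 equiv), CH2Cl2/Et2O, −78 °C
Reagents that add atoms: methylmagnesium bromide, C[Mg]Br
Why: Chelation-controlled Grignard addition, in which magnesium bridges the aldehyde oxygen and the ring oxygen so that methyl attacks the face of the chelate bearing the C10 hydrogen, should set C11 as S (threo to C10).

Step 10
Reactants: 16 4-(methoxymethoxy)benzaldehyde; 17 malonic acid
Product: 19 (E)-3-[4-(methoxymethoxy)phenyl]prop-2-enoic acid, via arylidenemalonic acid 18 (not isolated)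
Conditions: pyridine, piperidine (cat.), 90 °C; cold citric acid work-up
Reagents that add atoms: none
Why: Knoevenagel condensation followed by decarboxylation in pyridine (Doebner modification) gives the (E)-cinnamic acid, and the basic medium leaves the MOM ether intact.

Step 11
Reactants: 15 (11S) secondary alcohol; 19 (E)-3-[4-(methoxymethoxy)phenyl]prop-2-enoic acid
Product: 20 C11 (E)-4-(methoxymethoxy)cinnamate
Conditions: EDC·HCl, DMAP (cat.), CH2Cl2, 0 °C to rt
Reagents that add atoms: none
Why: Steglich esterification acylates the C11 hydroxyl with retention because the C11–O bond is never broken.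

Step 12
Reactants: 20 C11 (E)-4-(methoxymethoxy)cinnamate
Product: 21 C4 primary alcohol
Conditions: Bu4NF, AcOH, THF, 0 °C to rt
Reagents that add atoms: none
Why: Fluoride cleaves the Si–O bond of the primary silyl ether, and the acetic acid buffer keeps the medium from saponifying the cinnamate.

Step 13
Reactants: 21 C4 primary alcohol
Product: 22 C4 triflate
Conditions: Tf2O, 2,6-lutidine, CH2Cl2, −78 °C; cold work-up, used at once
Reagents that add atoms: trifluoromethanesulfonic anhydride, O=S(=O)(OS(=O)(=O)C(F)(F)F)C(F)(F)F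
Why: O-sulfonylation of the primary alcohol gives the triflate, the leaving group reactive enough for clean SN2 displacement next to the dioxolane oxygen.

Step 14
Reactants: 22 C4 triflate; 23 3,3,3-triethoxyprop-1-yne
Product: 25 ethyl ynoate (C4–C3≡C2–C1O2Et), via orthoester alkyne 24 (not isolated)
Conditions: 23, n-BuLi, THF, −78 °C; then 22, DMPU, −78 to −40 °C; then PPTS (cat.), THF/H2O, 0 °C
Reagents that add atoms: water, O
Why: SN2 alkylation of a lithium acetylide by a primary triflate proceeds at −78 °C, where acetylides do not yet add to a hindered conjugated ester, and the orthoester (a base-stable propiolate equivalent) is then hydrolysed to the ethyl ester by brief mild acid that spares the acetonide and the MOM ether.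

Step 15
Reactants: 25 ethyl ynoate
Product: 26 ethyl (Z)-enoate
Conditions: H2 (1 atm), Pd on CaCO3 poisoned with Pb(OAc)2, quinoline, EtOAc, rt, stopped at one equivalent
Reagents that add atoms: none
Why: Lindlar semihydrogenation delivers hydrogen syn to the alkyne to give the (Z)-enoate, while the conjugated trans-disubstituted cinnamate alkene is reduced far more slowly on the poisoned catalyst.

Step 16
Reactants: 26 ethyl (Z)-enoate
Product: 28 target CNP0417147.2, via dihydroxy ester 27 (not isolated)
Conditions: TFA/THF/H2O (2:2:1), 0 °C to rt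
Reagents that add atoms: none
Why: Aqueous acid hydrolyses the acetonide and the aryl MOM ether, and the freed C5 hydroxyl lactonises onto the (Z)-ester to the six-membered ring whereas the C6 hydroxyl could only form a seven-membered ring and stays free, with no stereocentre touched.

Compound list
1 | D-arabinose | O=C[C@@H](O)[C@H](O)[C@H](O)CO | starting material
2 | 3,4-O-isopropylidene-D-arabinopyranose (anomeric mixture) | OC1OC[C@H]2OC(C)(C)O[C@H]2[C@@H]1O | intermediate
3 | methyltriphenylphosphonium bromide | C[P+](c1ccccc1)(c1ccccc1)c1ccccc1.[Br-] | starting material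
4 | alkene diol, 1,2-dideoxy-4,5-O-isopropylidene-D-arabino-hex-1-enitol | C=C[C@@H](O)[C@@H]1OC(C)(C)O[C@@H]1CO | intermediate
5 | C4 O-TBDPS ether of 4 | C=C[C@@H](O)[C@@H]1OC(C)(C)O[C@@H]1CO[Si](c1ccccc1)(c1ccccc1)C(C)(C)C | intermediate
6 | C9 B-alkyl-9-borabicyclo[3.3.1]nonane from 5 | O[C@H](CCB1C2CCCC1CCC2)[C@@H]1OC(C)(C)O[C@@H]1CO[Si](c1ccccc1)(c1ccccc1)C(C)(C)C | intermediate
7 | C7,C9-diol, 2-deoxy-4,5-O-isopropylidene-6-O-TBDPS-D-arabino-hexitol | OCC[C@@H](O)[C@@H]1OC(C)(C)O[C@@H]1CO[Si](c1ccccc1)(c1ccccc1)C(C)(C)C | intermediate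
8 | C9 iodo alcohol | ICC[C@@H](O)[C@@H]1OC(C)(C)O[C@@H]1CO[Si](c1ccccc1)(c1ccccc1)C(C)(C)C | intermediate
9 | ethynyl p-tolyl sulfone | C#CS(=O)(=O)c1ccc(C)cc1 | starting material
10 | radical precursor, C9 iodide with O7 (E)-2-(p-tolylsulfonyl)vinyl ether | Cc1ccc(cc1)S(=O)(=O)/C=C/O[C@H](CCI)[C@@H]1OC(C)(C)O[C@@H]1CO[Si](c1ccccc1)(c1ccccc1)C(C)(C)C | intermediate
11 | cis-THF sulfone (5R,6S,7R,10S) | Cc1ccc(cc1)S(=O)(=O)C[C@@H]1CC[C@H]([C@@H]2OC(C)(C)O[C@@H]2CO[Si](c3ccccc3)(c3ccccc3)C(C)(C)C)O1 | intermediate
12 | C11-lithiated sulfone | Cc1ccc(cc1)S(=O)(=O)C([Li])[C@@H]1CC[C@H]([C@@H]2OC(C)(C)O[C@@H]2CO[Si](c3ccccc3)(c3ccccc3)C(C)(C)C)O1 | intermediate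
13 | C11 trimethylsilyloxy sulfone (C11 epimers) | Cc1ccc(cc1)S(=O)(=O)C(O[Si](C)(C)C)[C@@H]1CC[C@H]([C@@H]2OC(C)(C)O[C@@H]2CO[Si](c3ccccc3)(c3ccccc3)C(C)(C)C)O1 | intermediate
14 | cis-THF C11 aldehyde | O=C[C@@H]1CC[C@H]([C@@H]2OC(C)(C)O[C@@H]2CO[Si](c3ccccc3)(c3ccccc3)C(C)(C)C)O1 | intermediate
15 | (11S) secondary alcohol | C[C@H](O)[C@@H]1CC[C@H]([C@@H]2OC(C)(C)O[C@@H]2CO[Si](c3ccccc3)(c3ccccc3)C(C)(C)C)O1 | intermediate
16 | 4-(methoxymethoxy)benzaldehyde | COCOc1ccc(C=O)cc1 | starting material
17 | malonic acid | OC(=O)CC(=O)O | starting material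
18 | 2-[4-(methoxymethoxy)benzylidene]malonic acid | COCOc1ccc(C=C(C(=O)O)C(=O)O)cc1 | intermediate
19 | (E)-3-[4-(methoxymethoxy)phenyl]prop-2-enoic acid | COCOc1ccc(/C=C/C(=O)O)cc1 | intermediate
20 | C11 (E)-4-(methoxymethoxy)cinnamate, C4-OTBDPS | C[C@H](OC(=O)/C=C/c1ccc(OCOC)cc1)[C@@H]1CC[C@H]([C@@H]2OC(C)(C)O[C@@H]2CO[Si](c3ccccc3)(c3ccccc3)C(C)(C)C)O1 | intermediate
21 | C4 primary alcohol | C[C@H](OC(=O)/C=C/c1ccc(OCOC)cc1)[C@@H]1CC[C@H]([C@@H]2OC(C)(C)O[C@@H]2CO)O1 | intermediate
22 | C4 triflate | C[C@H](OC(=O)/C=C/c1ccc(OCOC)cc1)[C@@H]1CC[C@H]([C@@H]2OC(C)(C)O[C@@H]2COS(=O)(=O)C(F)(F)F)O1 | intermediate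
23 | 3,3,3-triethoxyprop-1-yne | C#CC(OCC)(OCC)OCC | starting material
24 | orthoester alkyne (C1 triethyl orthoester, C2≡C3) | C[C@H](OC(=O)/C=C/c1ccc(OCOC)cc1)[C@@H]1CC[C@H]([C@@H]2OC(C)(C)O[C@@H]2CC#CC(OCC)(OCC)OCC)O1 | intermediate
25 | ethyl ynoate | C[C@H](OC(=O)/C=C/c1ccc(OCOC)cc1)[C@@H]1CC[C@H]([C@@H]2OC(C)(C)O[C@@H]2CC#CC(=O)OCC)O1 | intermediate
26 | ethyl (Z)-enoate | C[C@H](OC(=O)/C=C/c1ccc(OCOC)cc1)[C@@H]1CC[C@H]([C@@H]2OC(C)(C)O[C@@H]2C/C=C\C(=O)OCC)O1 | intermediate
27 | C5,C6-dihydroxy ethyl (Z)-enoate with free phenol | C[C@H](OC(=O)/C=C/c1ccc(O)cc1)[C@@H]1CC[C@H]([C@H](O)[C@H](O)C/C=C\C(=O)OCC)O1 | intermediate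
28 | CNP0417147.2, (S)-1-[(2S,5R)-5-[(S)-hydroxy[(R)-6-oxo-3,6-dihydro-2H-pyran-2-yl]methyl]oxolan-2-yl]ethyl (E)-3-(4-hydroxyphenyl)prop-2-enoate | C[C@H](OC(=O)/C=C/c1ccc(O)cc1)[C@@H]1CC[C@H]([C@H](O)[C@H]2CC=CC(=O)O2)O1 | target

Total step count: 16. Longest linear sequence: 15 steps (steps 1–9 and 11–16, from D-arabinose); step 10 is a one-step side branch.

Steps most likely to fail

Step 8. The α-sulfonyl carbanion sits β to the ring oxygen, so E1cB ring opening to a hydroxy vinyl sulfone can compete. Re-closure could then scramble C10, and the enolisable α-alkoxy aldehyde may also be lost in the basic medium. The fallback oxidises C11 without any carbanion by using a sulfoxide in place of the sulfone. It sets out from iodo alcohol 8, which is added to ethynyl p-tolyl sulfoxide (N-methylmorpholine, CH2Cl2) to give the (E)-β-alkoxyvinyl sulfoxide F1 as a mixture at sulfur. The same Bu3SnH/AIBN closure should give the cis-THF sulfoxide F2. Pummerer rearrangement (trifluoroacetic anhydride, 2,4,6-collidine, MeCN, 0 °C) gives the α-trifluoroacetoxy sulfide F3, and aqueous NaHCO3 hydrolysis releases aldehyde 14, where the route is rejoined.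

Step 14. The acetylide may add to the cinnamate carbonyl or its double bond, or the β-alkoxy triflate may eliminate before substitution. The fallback builds the C2=C3 bond by olefination instead of alkylation. It sets out from alcohol 21, which is oxidised (Dess–Martin periodinane, NaHCO3, CH2Cl2) to the C4 aldehyde F4. Wittig methoxymethylenation (Ph3P=CHOMe from the phosphonium chloride and KN(SiMe3)2, THF, −78 °C) gives the enol ether F5. Hg(OAc)2 in aqueous THF followed by KI unmasks the homologous C3 aldehyde F6. A (Z)-selective Horner–Wadsworth–Emmons reaction with ethyl (diphenoxyphosphoryl)acetate (NaH, THF, −78 °C) then gives the (Z)-enoate 26 directly, bypassing steps 13–15.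

Step 9. Facial selectivity may be poor if the magnesium chelate between the aldehyde and ring oxygens is incompletely formed, since methyl is a small nucleophile. The fallback sets C11 by reduction instead of addition. It sets out from aldehyde 14, which is treated with MeMgBr in THF without regard to selectivity to give the C11-epimeric alcohols F7. Dess–Martin oxidation gives the methyl ketone F8. LiBH(s-Bu)3 in THF at −78 °C should then reduce it under non-chelation control, the bulky hydride arriving anti to the C10–O bond, to give the (11S) alcohol 15.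

Further compounds
F1 | step 8 | (E)-β-alkoxyvinyl p-tolyl sulfoxide C9 iodide (sulfur epimers) | Cc1ccc(cc1)S(=O)/C=C/O[C@H](CCI)[C@@H]1OC(C)(C)O[C@@H]1CO[Si](c1ccccc1)(c1ccccc1)C(C)(C)C
F2 | step 8 | cis-THF C11 p-tolyl sulfoxide (sulfur epimers) | Cc1ccc(cc1)S(=O)C[C@@H]1CC[C@H]([C@@H]2OC(C)(C)O[C@@H]2CO[Si](c3ccccc3)(c3ccccc3)C(C)(C)C)O1
F3 | step 8 | C11 α-trifluoroacetoxy p-tolyl sulfide (C11 epimers) | Cc1ccc(cc1)SC(OC(=O)C(F)(F)F)[C@@H]1CC[C@H]([C@@H]2OC(C)(C)O[C@@H]2CO[Si](c3ccccc3)(c3ccccc3)C(C)(C)C)O1
F4 | step 14 | C4 aldehyde | C[C@H](OC(=O)/C=C/c1ccc(OCOC)cc1)[C@@H]1CC[C@H]([C@@H]2OC(C)(C)O[C@@H]2C=O)O1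
F5 | step 14 | C3=C4 methyl enol ether (E/Z mixture) | C[C@H](OC(=O)/C=C/c1ccc(OCOC)cc1)[C@@H]1CC[C@H]([C@@H]2OC(C)(C)O[C@@H]2C=COC)O1
F6 | step 14 | C3 aldehyde | C[C@H](OC(=O)/C=C/c1ccc(OCOC)cc1)[C@@H]1CC[C@H]([C@@H]2OC(C)(C)O[C@@H]2CC=O)O1
F7 | step 9 | C11-epimeric secondary alcohols | CC(O)[C@@H]1CC[C@H]([C@@H]2OC(C)(C)O[C@@H]2CO[Si](c3ccccc3)(c3ccccc3)C(C)(C)C)O1
F8 | step 9 | C11 methyl ketone | CC(=O)[C@@H]1CC[C@H]([C@@H]2OC(C)(C)O[C@@H]2CO[Si](c3ccccc3)(c3ccccc3)C(C)(C)C)O1
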